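## Analysis of the target

Monochlorosulochrin (16) is a benzophenone: two benzene rings joined through one ketone carbon, with no further ring and no stereocentre, so every problem is one of regio- and chemoselectivity. Ring A carries the methyl ester at C1, the ketone at C2, a methoxy group at C3 and a free hydroxyl at C5. Ring B is bonded to the ketone at C1' and carries hydroxyls at C2' and C6', a methyl group at C4', chlorine at C5' and hydrogen at C3'. The ketone is flanked by four ortho substituents, so any late bond formation at this carbon is hindered. The ester next to the ketone can form lactol or pseudo-ester tautomers and can be attacked by a neighbouring carbanion. A ring B phenoxide can displace the C3 methoxy group to give a xanthone. Both rings are electron-rich toward electrophiles and oxidants, and the aryl chloride would not survive hydrogenolysis. The hard points are telling four phenolic oxygens apart (only one is methylated), placing a single methyl ester, and placing one chlorine on a ring B whose positions C3' and C5' would be equivalent without it, so that late chlorination would be statistical and would also compete with ring A. The strategy rests on ring B being a 2-acylresorcinol. C1' sits between the two oxygen-bearing carbons C2' and C6', which makes ring B the aromatic tautomer of a 2-acylcyclohexane-1,3-dione. Such a ring can be closed by a Claisen condensation of C1' onto a C6' ester, and the open chain can be stored as a 3-chloro-4-methyl-2-pyranone that already holds the chlorine and the methyl group on the future C5' and C4'.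

## Retrosynthetic reasoning

The target 16 is first traced back to the carboxylic acid 15, 2-(3-chloro-2,6-dihydroxy-4-methylbenzoyl)-5-hydroxy-3-methoxybenzoic acid, by cutting the O–CH3 bond of the ester. The methyl ester cannot be carried through the ring B construction (see below), so it is made last. The forward step has to alkylate the carboxyl group, the most acidic site, without touching three phenols.

Acid 15 comes from 14, tert-butyl 2-(3-chloro-2,6-dihydroxy-4-methylbenzoyl)-3-methoxy-5-(methoxymethoxy)benzoate. The tert-butyl ester and the methoxymethyl ether are both acid-labile, so one acidolysis removes both.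

In 14 the C1'–C6' bond of ring B is cut. This is the central disconnection. It is made here, and not at either aryl–carbonyl bond, because it avoids any intermolecular attack on the fourfold-hindered ketone carbon and because it fixes the ring B substitution pattern by connectivity. The precursor is the pyranone 12, tert-butyl 2-[2-(3-chloro-4-methyl-2-oxo-2H-pyran-6-yl)acetyl]-3-methoxy-5-(methoxymethoxy)benzoate. Alkoxide opening of its lactone gives the open-chain diketo enoate 13, whose C1' methylene lies between two ketones and closes onto the released ester. The pyranone ring oxygen becomes the C2' hydroxyl, the lactone carbonyl oxygen the C6' hydroxyl, and pyranone C3, C4 and C5 become C5' (Cl), C4' (CH3) and C3' (H). The forward reaction must make C1' attack the enoate ester and not the ring A ester. This is why the ring A carboxyl is carried as a tert-butyl ester.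

Pyranone 12 is a β-keto pyranone. Its ketone is taken back to the secondary alcohol 11, and the bond between the carbinol carbon and C1' is cut. This gives the ring A aldehyde 7, tert-butyl 2-formyl-3-methoxy-5-(methoxymethoxy)benzoate, and the lithium trienolate 10 of 3-chloro-4,6-dimethyl-2H-pyran-2-one (9). An aldehyde is chosen as the electrophile rather than an acyl derivative for three reasons: the carbon is flanked by two ortho substituents, an aldol addition does not release an acidic product that would consume a second equivalent of the nucleophile, and an activated acyl group next to a tert-butyl ester is prone to collapse to the anhydride.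

Pyranone 9 is traced to commercial 4,6-dimethyl-2H-pyran-2-one (8) by cutting the C3–Cl bond. C3 is the terminus of the cyclic dienyl ester and the expected site of electrophilic attack.

Aldehyde 7 is traced through the acid 6 to the methyl ester 5, methyl 2-formyl-3-methoxy-5-(methoxymethoxy)benzoate. The ester exchange is placed after the formylation and the phenol differentiation, because those steps are best run on a methyl ester, and before the aldol, because from there on the hindered ester is needed.

In 5 the two ether bonds are cut in turn, to 4 (free C3 hydroxyl) and then to methyl 2-formyl-3,5-dihydroxybenzoate (3). The formyl group distinguishes the two hydroxyls: the C3 hydroxyl is held in a hydrogen bond to the aldehyde, while the C5 hydroxyl, para to the aldehyde, is the more acidic and the more nucleophilic. Protection therefore goes to C5 first and the methyl group is then put on C3.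

Finally the C2–CHO bond of 3 is cut, leading to commercial methyl 3,5-dihydroxybenzoate (1). The two hydroxyls are equivalent at this stage, so formylation next to the ester (through the iminium salt 2) raises no regiochemical question between them.

## Alternatives that were turned down

Alternative 1: The anthraquinone A1 (7-chloro-8-hydroxy-1-methoxy-6-methyl-9,10-dioxo-9,10-dihydroanthracen-3-yl acetate) would be cleaved oxidatively between its non-chelated quinone carbonyl and the adjoining ring B carbon.
- Key step: a strongly electrophilic peracid adds to that carbonyl and the ring B carbon migrates to oxygen, expanding the central ring to the seven-membered aryl lactone A2 (2-chloro-1-hydroxy-10-methoxy-3-methyl-6,11-dioxo-6,11-dihydrodibenzo[b,e]oxepin-8-yl acetate).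
- For: methanolysis of A2 would open the lactone to the methyl ester and the ring B phenol and remove the acetate in one operation. On the endgame and on avoiding protecting-group exchange this plan is shorter than the chosen one. It also never requires a bond to be made at a hindered ketone.
- Against: a quinone carbonyl conjugated to two arenes is a poor Baeyer–Villiger substrate. The peracid needed would also attack the free phenol and the electron-rich rings. The two candidate migrating carbons are both meta to their oxygen substituents, so nothing in the structure clearly decides which aryl group migrates or which carbonyl is attacked. The chlorine would have to be placed regioselectively on A1 beforehand.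
- Comparison: the chosen strategy is longer, but every oxygen and the chlorine of ring B are traced to a defined atom of the pyranone, and the ring closes by a polar reaction under mild base.

Alternative 2: Ring A would be built by cycloaddition, cutting its C1–C2 and C5–C6 bonds.
- Key step: the ring B ynone ester A3 (methyl 4-[3-chloro-2,6-bis(methoxymethoxy)-4-methylphenyl]-4-oxobut-2-ynoate) reacts with the diene A4 (1,1-dimethoxy-3-(trimethylsilyloxy)buta-1,3-diene). The adduct aromatises by loss of one alkoxy group and the silyl group to give A5 (methyl 2-[3-chloro-2,6-bis(methoxymethoxy)-4-methylbenzoyl]-5-hydroxy-3-methoxybenzoate).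
- For: ring A would appear in one step with the methoxy group, the free hydroxyl and the methyl ester already differentiated. The chosen route spends five steps on this, so this plan is clearly stronger on that point.
- Against: the orientation depends on the ketone polarising the alkyne more strongly than the ester. The aroyl group here is twisted out of conjugation by two ortho substituents, so this bias is uncertain, and the wrong orientation would place the methoxy group next to the ester. Ring B would still have to be made as a separately chlorinated, doubly protected aryl unit, with the chlorine regiochemistry unsolved. A3 is a reactive Michael acceptor and A4 is moisture-sensitive.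
- Comparison: the chosen strategy gives up the short ring A construction in exchange for unambiguous regiochemistry in both rings.

Alternative 3: Ring B would be made from a pyranone by a pericyclic route, cutting C1'–C2' and C3'–C4'.
- Key step: the 3-aroyl pyranone A6 (methyl 2-[(5-chloro-4-hydroxy-6-methyl-2-oxo-2H-pyran-3-yl)carbonyl]-3-methoxy-5-(pivaloyloxy)benzoate) acts as an electron-poor diene across C3 and C6 toward the ketene acetal A7 (1,1-bis(trimethylsilyloxy)ethene). The bridged adduct decarboxylates and aromatises with loss of silanol to A8 (methyl 2-(3-chloro-2,6-dihydroxy-4-methylbenzoyl)-3-methoxy-5-(pivaloyloxy)benzoate).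
- For: the chlorine is again carried in from the pyranone. No carbanion is generated next to the ring A ester, so the methyl ester can be present from the start and only the pivalate remains to be removed. That is one step fewer at the end than in the chosen route.
- Against: A6 is a vinylogous acid. Its hydroxyl would protodesilylate A7, and as its enolate or silyl ether the diene becomes electron-rich and poorly matched to an electron-rich dienophile. The new bond to C6 must form at a methyl-substituted terminus next to the chlorine-bearing carbon. The decarboxylation needs heat that A7 tolerates poorly.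
- Comparison: the chosen strategy closes the same ring intramolecularly by an enolate-to-ester attack that needs no diene activation.

Key step: step 9

Remark on the chemistry: 6 is drawn as the open formyl acid although it may exist in part as its lactol tautomer. 12 is drawn as the diketone although it should be largely enolised. 11 is racemic and its stereocentre is removed in step 8.

## Route

Step 1
Reactants: 1 methyl 3,5-dihydroxybenzoate
Product: 3 methyl 2-formyl-3,5-dihydroxybenzoate, via the benzylidene iminium chloride 2 (not isolated)
Conditions: POCl3, DMF, MeCN, 0 °C to rt; then H2O, 50 °C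
Reagents that add atoms: N,N-dimethylformamide CN(C)C=O; water O
Why: Vilsmeier–Haack formylation of a resorcinol-type arene; the chloroiminium ion should attack C2, which is para to one hydroxyl and ortho to the other, rather than C4 between the two hydroxyls, and hydrolysis of 2 releases the aldehyde.

Step 2
Reactants: 3 methyl 2-formyl-3,5-dihydroxybenzoate
Product: 4 methyl 2-formyl-3-hydroxy-5-(methoxymethoxy)benzoate
Conditions: MOMCl (1.1 equiv), K2CO3 (1.1 equiv), acetone, 0 °C to rt
Reagents that add atoms: chloromethyl methyl ether COCCl
Why: Selective O-alkylation of the hydroxyl para to the aldehyde, as in 2,4-dihydroxybenzaldehydes; the C3 hydroxyl is tied up in a hydrogen bond to the formyl group and is less acidic, so one equivalent of base and electrophile should go to C5.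

Step 3
Reactants: 4 methyl 2-formyl-3-hydroxy-5-(methoxymethoxy)benzoate
Product: 5 methyl 2-formyl-3-methoxy-5-(methoxymethoxy)benzoate
Conditions: MeI, K2CO3, DMF, 40 °C
Reagents that add atoms: iodomethane CI
Why: Williamson methylation of the remaining chelated phenol under more forcing conditions; the aldehyde has no α-hydrogen and the acetal and ester are stable to carbonate.

Step 4
Reactants: 5 methyl 2-formyl-3-methoxy-5-(methoxymethoxy)benzoate
Product: 6 2-formyl-3-methoxy-5-(methoxymethoxy)benzoic acid
Conditions: LiOH, THF/H2O, 0 °C to rt; then cold 0.5 M HCl to pH 3–4
Reagents that add atoms: lithium hydroxide [Li+].[OH-]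
Why: Saponification of a methyl ester, accelerated by the neighbouring formyl group through its hydrate; the low temperature limits Cannizzaro reaction and the brief cold acidification spares the methoxymethyl ether.

Step 5
Reactants: 6 2-formyl-3-methoxy-5-(methoxymethoxy)benzoic acid
Product: 7 tert-butyl 2-formyl-3-methoxy-5-(methoxymethoxy)benzoate
Conditions: t-BuBr (excess), K2CO3, BnEt3NCl, DMAc, 55 °C
Reagents that add atoms: 2-bromo-2-methylpropane CC(C)(C)Br
Why: O-alkylation of the carboxylate under basic phase-transfer conditions; in base the acid is present as the open-chain carboxylate, so the normal ester and not the pseudo ester of the lactol should form, and the acid-labile acetal is not exposed to acid.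

Step 6
Reactants: 8 4,6-dimethyl-2H-pyran-2-one
Product: 9 3-chloro-4,6-dimethyl-2H-pyran-2-one
Conditions: NCS (1.05 equiv), AcOH, 55 °C, dark
Reagents that add atoms: N-chlorosuccinimide O=C1CCC(=O)N1Cl
Why: Electrophilic halogenation of a 2-pyranone; attack at C3 gives a cation delocalised over C4, C6 and the ring oxygen and stabilised by both methyl groups, so C3 should be preferred over C5, and exclusion of light avoids side-chain chlorination.

Step 7
Reactants: 9 3-chloro-4,6-dimethyl-2H-pyran-2-one; 7 tert-butyl 2-formyl-3-methoxy-5-(methoxymethoxy)benzoate
Product: 11 tert-butyl 2-[2-(3-chloro-4-methyl-2-oxo-2H-pyran-6-yl)-1-hydroxyethyl]-3-methoxy-5-(methoxymethoxy)benzoate (racemic), via lithium 3-chloro-4-methyl-6-methylidene-6H-pyran-2-olate 10 (not isolated)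
Conditions: LiN(SiMe3)2 (1.1 equiv), 9 (1.15 equiv), THF, −78 °C; then 7, −78 °C; AcOH quench at −78 °C
Reagents that add atoms: none
Why: Aldol addition of a laterally lithiated 6-methyl-2-pyranone; the C6 methyl gives the linearly conjugated trienolate 10, which is more delocalised than the anion from the C4 methyl, and it adds through its exocyclic carbon to the non-enolisable aldehyde. The new carbinol centre is formed without control and is removed in step 8; the cold quench is meant to prevent retro-aldol and attack of the alkoxide on the hindered tert-butyl ester.

Step 8
Reactants: 11 tert-butyl 2-[2-(3-chloro-4-methyl-2-oxo-2H-pyran-6-yl)-1-hydroxyethyl]-3-methoxy-5-(methoxymethoxy)benzoate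
Product: 12 tert-butyl 2-[2-(3-chloro-4-methyl-2-oxo-2H-pyran-6-yl)acetyl]-3-methoxy-5-(methoxymethoxy)benzoate
Conditions: Dess–Martin periodinane (1.3 equiv), CH2Cl2, 0 °C to rt
Reagents that add atoms: none
Why: Dess–Martin oxidation of a hindered benzylic secondary alcohol under near-neutral conditions; the acetal, the tert-butyl ester and the pyranone are inert, and a small excess of oxidant avoids oxidation of the newly activated methylene.

Step 9
Reactants: 12 tert-butyl 2-[2-(3-chloro-4-methyl-2-oxo-2H-pyran-6-yl)acetyl]-3-methoxy-5-(methoxymethoxy)benzoate
Product: 14 tert-butyl 2-(3-chloro-2,6-dihydroxy-4-methylbenzoyl)-3-methoxy-5-(methoxymethoxy)benzoate, via the open-chain diketo enoate 13 (not isolated)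
Conditions: Mg(OMe)2 (3 equiv), MeOH, 65 °C; then cold dilute HCl to pH 3
Reagents that add atoms: none
Why: The base first removes a proton from the C1' methylene; methoxide then adds to the lactone carbonyl and the ring opens at the acyl–oxygen bond to the magnesium chelate of 13, methyl ester of a 2-chloro-3-methyl enoate whose double-bond geometry is inherited from the ring, so the ester and the C2' ketone are held on the same side. C1', activated by both ketones and held by magnesium, attacks the methyl ester carbonyl in a 6-exo-trig Dieckmann-type Claisen closure that forms the C1'–C6' bond; methoxide leaves and the resulting acylcyclohexenedione tautomerises irreversibly to the resorcinol, which pulls the preceding equilibria forward. The closest known reaction type is the alkoxide-induced conversion of 6-(2-oxoalkyl)-2-pyranones into acylresorcinols and acylphloroglucinols. No stereocentre is formed. The selectivity needed is attack of C1' on the enoate ester rather than on the ring A ester (5-exo-trig closure to an indane-1,3-dione); the bulk and poor leaving-group ability of the tert-butyl ester, against an unhindered methyl ester, should secure it. The ring B pattern is fixed by connectivity: the pyranone ring oxygen becomes the C2' hydroxyl, the lactone carbonyl oxygen the C6' hydroxyl, and pyranone C3, C4 and C5 become C5' (Cl), C4' (CH3) and C3' (H). The moderate temperature and the magnesium counter-ion are chosen to limit displacement of the C3 methoxy group by a ring B phenoxide (xanthone formation).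

Step 10
Reactants: 14 tert-butyl 2-(3-chloro-2,6-dihydroxy-4-methylbenzoyl)-3-methoxy-5-(methoxymethoxy)benzoate
Product: 15 2-(3-chloro-2,6-dihydroxy-4-methylbenzoyl)-5-hydroxy-3-methoxybenzoic acid
Conditions: TFA/CH2Cl2 1:2, ethane-1,2-dithiol (5 equiv), 0 °C to rt
Reagents that add atoms: none
Why: Acidolysis of a tert-butyl ester (loss of 2-methylpropene) and of an aryl methoxymethyl ether in one operation; the dithiol traps the oxocarbenium ion as a dithioacetal so that it cannot alkylate the free positions of the two phenolic rings, and the aryl methyl ether and aryl chloride are stable.

Step 11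
Reactants: 15 2-(3-chloro-2,6-dihydroxy-4-methylbenzoyl)-5-hydroxy-3-methoxybenzoic acid
Product: 16 monochlorosulochrin, methyl 2-(3-chloro-2,6-dihydroxy-4-methylbenzoyl)-5-hydroxy-3-methoxybenzoate
Conditions: TMSCHN2 (1.1 equiv), toluene/MeOH 4:1, 0 °C; AcOH quench
Reagents that add atoms: trimethylsilyldiazomethane C[Si](C)(C)C=[N+]=[N-]
Why: Diazoalkane esterification; only the carboxylic acid is acidic enough to protonate the reagent rapidly at 0 °C, the ring B hydroxyls are hydrogen-bonded to the ketone, and reaction through the carboxylate gives the normal ester rather than a pseudo ester.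

## Compound list

1 | methyl 3,5-dihydroxybenzoate | COC(=O)c1cc(O)cc(O)c1 | starting material
2 | N-[2,4-dihydroxy-6-(methoxycarbonyl)benzylidene]-N-methylmethanaminium chloride | COC(=O)c1cc(O)cc(O)c1C=[N+](C)C.[Cl-] | intermediate (not isolated)
3 | methyl 2-formyl-3,5-dihydroxybenzoate | COC(=O)c1cc(O)cc(O)c1C=O | intermediate
4 | methyl 2-formyl-3-hydroxy-5-(methoxymethoxy)benzoate | COC(=O)c1cc(OCOC)cc(O)c1C=O | intermediate
5 | methyl 2-formyl-3-methoxy-5-(methoxymethoxy)benzoate | COC(=O)c1cc(OCOC)cc(OC)c1C=O | intermediate
6 | 2-formyl-3-methoxy-5-(methoxymethoxy)benzoic acid | OC(=O)c1cc(OCOC)cc(OC)c1C=O | intermediate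
7 | tert-butyl 2-formyl-3-methoxy-5-(methoxymethoxy)benzoate | CC(C)(C)OC(=O)c1cc(OCOC)cc(OC)c1C=O | intermediate
8 | 4,6-dimethyl-2H-pyran-2-one | CC1=CC(C)=CC(=O)O1 | starting material
9 | 3-chloro-4,6-dimethyl-2H-pyran-2-one | CC1=CC(C)=C(Cl)C(=O)O1 | intermediate
10 | lithium 3-chloro-4-methyl-6-methylidene-6H-pyran-2-olate | [Li]OC1=C(Cl)C(C)=CC(=C)O1 | intermediate (not isolated)
11 | tert-butyl 2-[2-(3-chloro-4-methyl-2-oxo-2H-pyran-6-yl)-1-hydroxyethyl]-3-methoxy-5-(methoxymethoxy)benzoate (racemic) | CC(C)(C)OC(=O)c1cc(OCOC)cc(OC)c1C(O)CC1=CC(C)=C(Cl)C(=O)O1 | intermediate
12 | tert-butyl 2-[2-(3-chloro-4-methyl-2-oxo-2H-pyran-6-yl)acetyl]-3-methoxy-5-(methoxymethoxy)benzoate | CC(C)(C)OC(=O)c1cc(OCOC)cc(OC)c1C(=O)CC1=CC(C)=C(Cl)C(=O)O1 | intermediate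
13 | tert-butyl 2-[(5E)-6-chloro-7-methoxy-5-methyl-3,7-dioxohept-5-enoyl]-3-methoxy-5-(methoxymethoxy)benzoate (present as its magnesium enolate) | COC(=O)/C(Cl)=C(/C)CC(=O)CC(=O)c1c(OC)cc(OCOC)cc1C(=O)OC(C)(C)C | intermediate (not isolated)
14 | tert-butyl 2-(3-chloro-2,6-dihydroxy-4-methylbenzoyl)-3-methoxy-5-(methoxymethoxy)benzoate | CC(C)(C)OC(=O)c1cc(OCOC)cc(OC)c1C(=O)c1c(O)cc(C)c(Cl)c1O | intermediate
15 | 2-(3-chloro-2,6-dihydroxy-4-methylbenzoyl)-5-hydroxy-3-methoxybenzoic acid | OC(=O)c1cc(O)cc(OC)c1C(=O)c1c(O)cc(C)c(Cl)c1O | intermediate
16 | monochlorosulochrin, methyl 2-(3-chloro-2,6-dihydroxy-4-methylbenzoyl)-5-hydroxy-3-methoxybenzoate | COC(=O)c1cc(O)cc(OC)c1C(=O)c1c(O)cc(C)c(Cl)c1O | target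

## Step count and least certain steps

Total: 11 steps. Longest linear sequence: 10 steps (steps 1 to 5 and 7 to 11, from 1 to 16); step 6 is a one-step side branch.

Step 9 (key step). The most likely failure is that ring opening stalls. The substrate is deprotonated at C1' before methoxide can add, and the delocalised anion lowers the electrophilicity of the lactone carbonyl. The opened chain could also be diverted into retro-Claisen cleavage of the 1,3-diketone, or into slow closure onto the ring A ester on long heating. The fallback gives up the pyranone and forms the benzophenone by aryllithium addition, setting out from 7 and coming back at 15. Commercial orcinol would be monochlorinated (SO2Cl2, Et2O) to 4-chloro-5-methylbenzene-1,3-diol F1 and protected (MOMCl, i-Pr2NEt) as 2-chloro-1,5-bis(methoxymethoxy)-3-methylbenzene F2. Directed lithiation between the two acetal oxygens (n-BuLi, THF, 0 °C) would give [3-chloro-2,6-bis(methoxymethoxy)-4-methylphenyl]lithium F3. Addition of F3 to 7 at −78 °C with a cold quench would give tert-butyl 2-{[3-chloro-2,6-bis(methoxymethoxy)-4-methylphenyl](hydroxy)methyl}-3-methoxy-5-(methoxymethoxy)benzoate F4. Dess–Martin oxidation would give tert-butyl 2-[3-chloro-2,6-bis(methoxymethoxy)-4-methylbenzoyl]-3-methoxy-5-(methoxymethoxy)benzoate F5. The acidolysis conditions of step 10 would then remove the tert-butyl ester and all three acetals and return to the route at 15.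

Step 7. The most likely failure is cyclisation of the lithium alkoxide of 11 onto the neighbouring tert-butyl ester (phthalide formation with loss of tert-butoxide), or reversal of the aldol on warming. The carbinol is pressed against the ester by the two ortho substituents. A lesser risk is competing deprotonation at the C4 methyl of 9, which equilibration toward the more delocalised trienolate should correct. The fallback replaces the aldol and oxidation by a direct acylation, setting out from 7 and coming back at 12. Pinnick oxidation (NaClO2, NaH2PO4, 2-methyl-2-butene, t-BuOH/H2O) would give 2-(tert-butoxycarbonyl)-6-methoxy-4-(methoxymethoxy)benzoic acid F6. Cyanuric fluoride and pyridine in CH2Cl2 would convert it to 2-(tert-butoxycarbonyl)-6-methoxy-4-(methoxymethoxy)benzoyl fluoride F7. An acyl fluoride is chosen because it does not ionise toward the neighbouring ester as a chloride would. Treatment of F7 with two equivalents of 10 at −78 °C (the second equivalent deprotonates the product) would give 12 directly.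

Step 6. The most likely failure is chlorination at C5 as well as at C3, or double chlorination, because the ring oxygen activates both positions. The fallback brings the halogen in by addition and elimination and then exchanges it, setting out from 8 and coming back at 9. Bromine in CH2Cl2 followed by Et3N (1,4-addition across the diene, then loss of HBr) would give 3-bromo-4,6-dimethyl-2H-pyran-2-one F8. Halogen exchange with CuCl in DMF at 130 °C would then give 9.

Step 10. The most likely failure is re-addition of the methoxymethyl and tert-butyl cations to the activated free positions (C3' of ring B, C4 and C6 of ring A) before the scavenger captures them. The fallback avoids a pool of free cations in strong protic acid, setting out from 14 and coming back at 15. Me3SiBr in CH2Cl2 at −30 to 0 °C would cleave the acetal and the tert-butyl ester as covalent halides and silyl derivatives, and aqueous methanol would then release 15. No new isolated compound is involved.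

Step 11. The most likely failure is over-alkylation: the diazoalkane also methylates the most acidic phenol, the C5 hydroxyl para to the ketone. The fallback uses acidity instead of rate of protonation, setting out from 15 and coming back at 16. One equivalent of KHCO3 in DMF would form only the carboxylate, which would be alkylated with MeI at rt. No new compound is involved.

## Further compounds

F1 | step 9 | 4-chloro-5-methylbenzene-1,3-diol | Cc1cc(O)cc(O)c1Cl
F2 | step 9 | 2-chloro-1,5-bis(methoxymethoxy)-3-methylbenzene | Cc1cc(OCOC)cc(OCOC)c1Cl
F3 | step 9 | [3-chloro-2,6-bis(methoxymethoxy)-4-methylphenyl]lithium | [Li]c1c(OCOC)cc(C)c(Cl)c1OCOC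
F4 | step 9 | tert-butyl 2-{[3-chloro-2,6-bis(methoxymethoxy)-4-methylphenyl](hydroxy)methyl}-3-methoxy-5-(methoxymethoxy)benzoate (racemic) | CC(C)(C)OC(=O)c1cc(OCOC)cc(OC)c1C(O)c1c(OCOC)cc(C)c(Cl)c1OCOC
F5 | step 9 | tert-butyl 2-[3-chloro-2,6-bis(methoxymethoxy)-4-methylbenzoyl]-3-methoxy-5-(methoxymethoxy)benzoate | CC(C)(C)OC(=O)c1cc(OCOC)cc(OC)c1C(=O)c1c(OCOC)cc(C)c(Cl)c1OCOC
F6 | step 7 | 2-(tert-butoxycarbonyl)-6-methoxy-4-(methoxymethoxy)benzoic acid | CC(C)(C)OC(=O)c1cc(OCOC)cc(OC)c1C(=O)O
F7 | step 7 | 2-(tert-butoxycarbonyl)-6-methoxy-4-(methoxymethoxy)benzoyl fluoride | CC(C)(C)OC(=O)c1cc(OCOC)cc(OC)c1C(=O)F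
F8 | step 6 | 3-bromo-4,6-dimethyl-2H-pyran-2-one | CC1=CC(C)=C(Br)C(=O)O1
F0 | step 10 | none | none
F0 | step 11 | none | none
A1 | alternative 1 | 7-chloro-8-hydroxy-1-methoxy-6-methyl-9,10-dioxo-9,10-dihydroanthracen-3-yl acetate | CC(=O)Oc1cc(OC)c2C(=O)c3c(O)c(Cl)c(C)cc3C(=O)c2c1
A2 | alternative 1 | 2-chloro-1-hydroxy-10-methoxy-3-methyl-6,11-dioxo-6,11-dihydrodibenzo[b,e]oxepin-8-yl acetate | O=C1Oc2cc(C)c(Cl)c(O)c2C(=O)c2c(OC)cc(OC(C)=O)cc12
A3 | alternative 2 | methyl 4-[3-chloro-2,6-bis(methoxymethoxy)-4-methylphenyl]-4-oxobut-2-ynoate | COC(=O)C#CC(=O)c1c(OCOC)cc(C)c(Cl)c1OCOC
A4 | alternative 2 | 1,1-dimethoxy-3-(trimethylsilyloxy)buta-1,3-diene | COC(OC)=CC(=C)O[Si](C)(C)C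
A5 | alternative 2 | methyl 2-[3-chloro-2,6-bis(methoxymethoxy)-4-methylbenzoyl]-5-hydroxy-3-methoxybenzoate | COC(=O)c1cc(O)cc(OC)c1C(=O)c1c(OCOC)cc(C)c(Cl)c1OCOC
A6 | alternative 3 | methyl 2-[(5-chloro-4-hydroxy-6-methyl-2-oxo-2H-pyran-3-yl)carbonyl]-3-methoxy-5-(pivaloyloxy)benzoate | COC(=O)c1cc(OC(=O)C(C)(C)C)cc(OC)c1C(=O)C1=C(O)C(Cl)=C(C)OC1=O
A7 | alternative 3 | 1,1-bis(trimethylsilyloxy)ethene | C=C(O[Si](C)(C)C)O[Si](C)(C)C
A8 | alternative 3 | methyl 2-(3-chloro-2,6-dihydroxy-4-methylbenzoyl)-3-methoxy-5-(pivaloyloxy)benzoate | COC(=O)c1cc(OC(=O)C(C)(C)C)cc(OC)c1C(=O)c1c(O)cc(C)c(Cl)c1O
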